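**Strategy.** Everything rests on disconnecting the C8–O bond last. The A ring is carried as a plain phloroglucinol-type ring and the 8-oxygen is installed on the finished flavonol, copying the presumed biosynthesis (flavonol 8-hydroxylation, then O-methylation). The key step, an Elbs persulfate oxidation, turns C8–H into C8–OH in one operation: the chelated 5-OH phenoxide directs the oxidant only to its para carbon C8, which fixes the 5,7,8-pattern and leaves the new 8-OH as the only non-chelated phenol for methylation. Its precursor is 3,7,3',5'-tetra-O-benzyl-4'-O-methylmyricetin with free 5-OH, built from phloracetophenone and a 4-O-methylgallate by chalcone chemistry.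

Key step: step 9

Assumption: the target SMILES contains no stereocentre, so the compound is achiral and no enantiocontrol is needed; the only stereo-element in the route is the E-alkene of chalcone 7.

**Route**

Step 1
Reactants: 1 2',4',6'-trihydroxyacetophenone
Product: 2 1-[2,4-bis(benzyloxy)-6-hydroxyphenyl]ethanone
Conditions: BnBr (2.1 equiv), K2CO3, acetone, reflux
Reagents that add atoms: benzyl bromide, BrCc1ccccc1
Why: Williamson etherification in which the 2-OH, hydrogen-bonded to the acetyl carbonyl, is the least nucleophilic phenol, so two equivalents of benzyl bromide should stop at the 4,6-di-O-benzyl ether.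

Step 2
Reactants: 3 methyl 3,5-dihydroxy-4-methoxybenzoate
Product: 4 methyl 3,5-bis(benzyloxy)-4-methoxybenzoate
Conditions: BnBr (2.4 equiv), K2CO3, DMF, 60 °C
Reagents that add atoms: benzyl bromide, BrCc1ccccc1
Why: Williamson etherification of both free phenols, with no selectivity issue because the 4-methoxy group of the future B ring is already in place.

Step 3
Reactants: 4 methyl 3,5-bis(benzyloxy)-4-methoxybenzoate
Product: 5 [3,5-bis(benzyloxy)-4-methoxyphenyl]methanol
Conditions: LiAlH4, THF, 0 °C to rt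
Reagents that add atoms: none
Why: Hydride reduction of the aryl ester to the benzylic alcohol, to which benzyl and methyl aryl ethers are inert.

Step 4
Reactants: 5 [3,5-bis(benzyloxy)-4-methoxyphenyl]methanol
Product: 6 3,5-bis(benzyloxy)-4-methoxybenzaldehyde
Conditions: activated MnO2, CH2Cl2, rt
Reagents that add atoms: none
Why: Manganese dioxide oxidation is selective for benzylic alcohols and should stop cleanly at the aldehyde.

Step 5
Reactants: 2 1-[2,4-bis(benzyloxy)-6-hydroxyphenyl]ethanone; 6 3,5-bis(benzyloxy)-4-methoxybenzaldehyde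
Product: 7 (E)-1-[2,4-bis(benzyloxy)-6-hydroxyphenyl]-3-[3,5-bis(benzyloxy)-4-methoxyphenyl]prop-2-en-1-one
Conditions: aq. KOH, EtOH/THF, rt
Reagents that add atoms: none
Why: Claisen–Schmidt aldol condensation of the methyl ketone enolate with the non-enolisable aldehyde, in which E1cB dehydration should give the conjugated E-enone as the thermodynamic isomer.

Step 6
Reactants: 7 (E)-1-[2,4-bis(benzyloxy)-6-hydroxyphenyl]-3-[3,5-bis(benzyloxy)-4-methoxyphenyl]prop-2-en-1-one
Product: 8 5,7-bis(benzyloxy)-2-[3,5-bis(benzyloxy)-4-methoxyphenyl]-3-hydroxy-4H-chromen-4-one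
Conditions: 30% H2O2, aq. NaOH, MeOH/THF, 0 °C to rt
Reagents that add atoms: hydrogen peroxide, OO
Why: Algar–Flynn–Oyamada reaction, in which alkaline hydroperoxide oxidation of the 2'-hydroxychalcone with 6-endo closure by the phenoxide and in situ dehydrogenation should give the 3-hydroxyflavone while benzyl ethers are untouched.

Step 7
Reactants: 8 5,7-bis(benzyloxy)-2-[3,5-bis(benzyloxy)-4-methoxyphenyl]-3-hydroxy-4H-chromen-4-one
Product: 9 7-(benzyloxy)-2-[3,5-bis(benzyloxy)-4-methoxyphenyl]-3,5-dihydroxy-4H-chromen-4-one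
Conditions: conc. HCl, AcOH, 40 °C
Reagents that add atoms: none
Why: Carbonyl-assisted selective acidolysis of a benzyl ether, since only the 5-benzyloxy oxygen lies peri to the protonated C4 carbonyl and its cleavage is driven by formation of the chelated 5-OH, so the other aryl benzyl ethers should survive.

Step 8
Reactants: 9 7-(benzyloxy)-2-[3,5-bis(benzyloxy)-4-methoxyphenyl]-3,5-dihydroxy-4H-chromen-4-one
Product: 10 3,7-bis(benzyloxy)-2-[3,5-bis(benzyloxy)-4-methoxyphenyl]-5-hydroxy-4H-chromen-4-one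
Conditions: BnBr (1.1 equiv), K2CO3, DMF, rt
Reagents that add atoms: benzyl bromide, BrCc1ccccc1
Why: Williamson benzylation of the acidic 3-enol, with the 5-OH left free because its six-membered hydrogen bond to C4=O makes it the least reactive hydroxyl of a flavonol under carbonate conditions.

Step 9
Reactants: 10 3,7-bis(benzyloxy)-2-[3,5-bis(benzyloxy)-4-methoxyphenyl]-5-hydroxy-4H-chromen-4-one
Product: 12 3,7-bis(benzyloxy)-2-[3,5-bis(benzyloxy)-4-methoxyphenyl]-5,8-dihydroxy-4H-chromen-4-one, via potassium flavon-8-yl sulfate 11 (not isolated)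
Conditions: K2S2O8 (1.5 equiv), aq. KOH, pyridine, 0 °C to rt; then aq. HCl, Na2SO3, dioxane, 85 °C
Reagents that add atoms: potassium peroxodisulfate, [K+].[K+].[O-]S(=O)(=O)OOS([O-])(=O)=O
Why: In aqueous alkali the chelated 5-OH of 10 is ionised and the phenoxide, reacting through its para carbon C8 (further activated by the ortho 7-benzyloxy group and ring O1), attacks a peroxide oxygen of peroxodisulfate in an SN2-type displacement of sulfate; rearomatisation gives aryl sulfate 11, whose electron-poor sulfate group shields the new oxygen from over-oxidation until acid hydrolysis (S–O cleavage) releases the 8-OH of 12. The closest known reaction type is the Elbs persulfate oxidation of phenols, which is established for 5-hydroxyflavone and 5-hydroxyflavonol ethers as an entry to their 5,8-dihydroxy derivatives. No ring is closed and no stereocentre is formed. The selectivity needed is C8 over C6 and ring A over ring B: the Elbs reaction is inherently para-selective, C6 is only an ortho position flanked by O5 and the 7-benzyloxy group, and ring B carries no free phenol and so cannot form the nucleophilic phenoxide. The C2=C3 enol is masked as its benzyl ether, so the oxidation-sensitive flavonol enolate is never exposed to persulfate, and cold dilute alkali should spare the pyranone ring.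

Step 10
Reactants: 12 3,7-bis(benzyloxy)-2-[3,5-bis(benzyloxy)-4-methoxyphenyl]-5,8-dihydroxy-4H-chromen-4-one
Product: 13 3,7-bis(benzyloxy)-2-[3,5-bis(benzyloxy)-4-methoxyphenyl]-5-hydroxy-8-methoxy-4H-chromen-4-one
Conditions: MeI (1.1 equiv), K2CO3, acetone, rt, Ar
Reagents that add atoms: iodomethane, CI
Why: Williamson methylation that should be selective for the 8-OH, the only phenol not chelated to C4=O, with argon preventing aerial oxidation of the hydroquinone-type A ring to the 5,8-quinone.

Step 11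
Reactants: 13 3,7-bis(benzyloxy)-2-[3,5-bis(benzyloxy)-4-methoxyphenyl]-5-hydroxy-8-methoxy-4H-chromen-4-one
Product: 14 2-(3,5-dihydroxy-4-methoxyphenyl)-3,5,7-trihydroxy-8-methoxy-4H-chromen-4-one (CNP0103387.0)
Conditions: H2 (1 atm), 10% Pd/C, THF/MeOH, rt
Reagents that add atoms: none
Why: Catalytic hydrogenolysis should cleave all four O-benzyl groups while the two methyl ethers and the tetrasubstituted, vinylogous-ester C2=C3 bond of the flavonol are not reduced.

**Compound list**

1 | 2',4',6'-trihydroxyacetophenone | CC(=O)c1c(O)cc(O)cc1O | starting material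
2 | 1-[2,4-bis(benzyloxy)-6-hydroxyphenyl]ethanone | CC(=O)c1c(O)cc(OCc2ccccc2)cc1OCc1ccccc1 | intermediate
3 | methyl 3,5-dihydroxy-4-methoxybenzoate | COC(=O)c1cc(O)c(OC)c(O)c1 | starting material
4 | methyl 3,5-bis(benzyloxy)-4-methoxybenzoate | COC(=O)c1cc(OCc2ccccc2)c(OC)c(OCc2ccccc2)c1 | intermediate
5 | [3,5-bis(benzyloxy)-4-methoxyphenyl]methanol | OCc1cc(OCc2ccccc2)c(OC)c(OCc2ccccc2)c1 | intermediate
6 | 3,5-bis(benzyloxy)-4-methoxybenzaldehyde | O=Cc1cc(OCc2ccccc2)c(OC)c(OCc2ccccc2)c1 | intermediate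
7 | (E)-1-[2,4-bis(benzyloxy)-6-hydroxyphenyl]-3-[3,5-bis(benzyloxy)-4-methoxyphenyl]prop-2-en-1-one | O=C(/C=C/c1cc(OCc2ccccc2)c(OC)c(OCc2ccccc2)c1)c1c(O)cc(OCc2ccccc2)cc1OCc1ccccc1 | intermediate
8 | 5,7-bis(benzyloxy)-2-[3,5-bis(benzyloxy)-4-methoxyphenyl]-3-hydroxy-4H-chromen-4-one | COc1c(OCc2ccccc2)cc(-c2oc3cc(OCc4ccccc4)cc(OCc4ccccc4)c3c(=O)c2O)cc1OCc1ccccc1 | intermediate
9 | 7-(benzyloxy)-2-[3,5-bis(benzyloxy)-4-methoxyphenyl]-3,5-dihydroxy-4H-chromen-4-one | COc1c(OCc2ccccc2)cc(-c2oc3cc(OCc4ccccc4)cc(O)c3c(=O)c2O)cc1OCc1ccccc1 | intermediate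
10 | 3,7-bis(benzyloxy)-2-[3,5-bis(benzyloxy)-4-methoxyphenyl]-5-hydroxy-4H-chromen-4-one | COc1c(OCc2ccccc2)cc(-c2oc3cc(OCc4ccccc4)cc(O)c3c(=O)c2OCc2ccccc2)cc1OCc1ccccc1 | intermediate
11 | potassium 3,7-bis(benzyloxy)-2-[3,5-bis(benzyloxy)-4-methoxyphenyl]-5-hydroxy-4-oxo-4H-chromen-8-yl sulfate | COc1c(OCc2ccccc2)cc(-c2oc3c(OS(=O)(=O)[O-])c(OCc4ccccc4)cc(O)c3c(=O)c2OCc2ccccc2)cc1OCc1ccccc1.[K+] | intermediate
12 | 3,7-bis(benzyloxy)-2-[3,5-bis(benzyloxy)-4-methoxyphenyl]-5,8-dihydroxy-4H-chromen-4-one | COc1c(OCc2ccccc2)cc(-c2oc3c(O)c(OCc4ccccc4)cc(O)c3c(=O)c2OCc2ccccc2)cc1OCc1ccccc1 | intermediate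
13 | 3,7-bis(benzyloxy)-2-[3,5-bis(benzyloxy)-4-methoxyphenyl]-5-hydroxy-8-methoxy-4H-chromen-4-one | COc1c(OCc2ccccc2)cc(-c2oc3c(OC)c(OCc4ccccc4)cc(O)c3c(=O)c2OCc2ccccc2)cc1OCc1ccccc1 | intermediate
14 | 2-(3,5-dihydroxy-4-methoxyphenyl)-3,5,7-trihydroxy-8-methoxy-4H-chromen-4-one | COc1c(O)cc(-c2oc3c(OC)c(O)cc(O)c3c(=O)c2O)cc1O | target

**Step count and risks**

Total step count: 11. Longest linear sequence: 10 steps (3 to 14 through steps 2 to 11); step 1 supplies the second fragment.

Steps most likely to fail: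

1. Step 9 (Elbs oxidation). The strongly chelated and poorly soluble phenoxide may convert only partly. The hydroquinone-type product may be oxidised further, and the pyranone may open in alkali. Fallback: setting out from 8, benzylation of the 3-OH (BnBr, K2CO3, DMF) should give 3,5,7-tris(benzyloxy)-2-[3,5-bis(benzyloxy)-4-methoxyphenyl]-4H-chromen-4-one F1. Electrophilic iodination (NIS, cat. TFA, MeCN) should occur at C8, which is para to the 5-alkoxy group, to give the 8-iodo pentabenzyl ether F2. Copper-catalysed Ullmann methoxylation (NaOMe, CuI, DMF/MeOH, 110 °C) should then give the 8-methoxy pentabenzyl ether F3. Hydrogenolysis (H2, Pd/C) brings the sequence back to the route at 14.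

2. Step 6 (Algar–Flynn–Oyamada reaction). The 6'-benzyloxy group twists the enone, so 5-exo closure to an aurone may compete with flavonol formation. Fallback: setting out from 7, iodine-catalysed oxidative cyclisation (cat. I2, DMSO, 120 °C) should give 5,7-bis(benzyloxy)-2-[3,5-bis(benzyloxy)-4-methoxyphenyl]-4H-chromen-4-one F4. Epoxidation of its C2=C3 bond with dimethyldioxirane (acetone/CH2Cl2, 0 °C) should give the racemic 2,3-epoxyflavanone F5. Acid-catalysed opening and tautomerisation (cat. TsOH) returns to the route at 8.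

3. Step 7 (selective 5-O-debenzylation). Acidolysis may spread to the 7-O or B-ring benzyl ethers, or conversion may be incomplete. Fallback: setting out from 8, all benzyl groups are removed by hydrogenolysis (H2, Pd/C, THF/MeOH) to give 2-(3,5-dihydroxy-4-methoxyphenyl)-3,5,7-trihydroxy-4H-chromen-4-one F6. Benzylation with BnBr (4.2 equiv) and K2CO3 in DMF should then alkylate every hydroxyl except the chelated 5-OH, and returns to the route at 10.

**Further compounds**

F1 | step 9 | 3,5,7-tris(benzyloxy)-2-[3,5-bis(benzyloxy)-4-methoxyphenyl]-4H-chromen-4-one | COc1c(OCc2ccccc2)cc(-c2oc3cc(OCc4ccccc4)cc(OCc4ccccc4)c3c(=O)c2OCc2ccccc2)cc1OCc1ccccc1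
F2 | step 9 | 3,5,7-tris(benzyloxy)-2-[3,5-bis(benzyloxy)-4-methoxyphenyl]-8-iodo-4H-chromen-4-one | COc1c(OCc2ccccc2)cc(-c2oc3c(I)c(OCc4ccccc4)cc(OCc4ccccc4)c3c(=O)c2OCc2ccccc2)cc1OCc1ccccc1
F3 | step 9 | 3,5,7-tris(benzyloxy)-2-[3,5-bis(benzyloxy)-4-methoxyphenyl]-8-methoxy-4H-chromen-4-one | COc1c(OCc2ccccc2)cc(-c2oc3c(OC)c(OCc4ccccc4)cc(OCc4ccccc4)c3c(=O)c2OCc2ccccc2)cc1OCc1ccccc1
F4 | step 6 | 5,7-bis(benzyloxy)-2-[3,5-bis(benzyloxy)-4-methoxyphenyl]-4H-chromen-4-one | COc1c(OCc2ccccc2)cc(-c2cc(=O)c3c(OCc4ccccc4)cc(OCc4ccccc4)cc3o2)cc1OCc1ccccc1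
F5 | step 6 | racemic 5,7-bis(benzyloxy)-2-[3,5-bis(benzyloxy)-4-methoxyphenyl]-2,3-epoxychroman-4-one (cis-fused epoxide, both enantiomers) | COc1c(OCc2ccccc2)cc(C23OC2C(=O)c2c(OCc4ccccc4)cc(OCc4ccccc4)cc2O3)cc1OCc1ccccc1
F6 | step 7 | 2-(3,5-dihydroxy-4-methoxyphenyl)-3,5,7-trihydroxy-4H-chromen-4-one | COc1c(O)cc(-c2oc3cc(O)cc(O)c3c(=O)c2O)cc1O
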